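The readings are simulated for substances that don't exist.

**A sum.** I began by adding substrate and target in the north run: between 1.25 d and 3.00 d the sum fell at 0.0331 d⁻¹, as a fraction of the charge.

all flasks: gas phase 50 mM (held)

| charge | substrate | remark | time |
|---|---|---|---|
| south-east | 0.50 M | the very flask that is asked about, followed so far |  |
| north | 1 M | run made earlier |  |
| flask | 0.50 M |  | 3.0 d |

south-east run (percent of the substrate charged)

| time / h | target / % | substrate / % |
|---|---|---|
| 1.00 | 5.2 | 62.2 |
| 2.50 | 10.1 | 48.9 |
| 6.00 | 15.1 | 44.3 |
| 12.0 | 17.7 | 42.2 |

north run (percent of the substrate charged)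

| time / d | target / % | substrate / % |
|---|---|---|
| 0.250 | 12.9 | 45.6 |
| 0.500 | 15.4 | 43.1 |
| 1.25 | 15.0 | 40.2 |
| 3.00 | 13.7 | 35.7 |

(standard deviation of a reading: 0.5 percentage points)

- the numbers in the tables scatter with a standard deviation of 0.5 percentage points
- at the start none of the gas phase is in solution

1. the target standing at 3.0 d, as a percentage of the substrate charged
2. concentration of dissolved gas in solution at 3.0 d, in percent of saturation

**Gas number.** I supposed that each unit lost had cost two of dissolved gas, one to make target and one to remove it. North had 12.9% of its 1 M charge as target at 0.250 d, so up to then transfer supplied at least 21.5 mM h⁻¹ on average. For the flask at 0.50 M, that gives 0.0642. I took this gas number, late gas demand over transfer, as the fraction by which dissolved gas stands below saturation. The demand is a supposition and the supply a floor, so the number is an estimate.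

**Reading it.** The number is small, so I put the flask's dissolved gas near 93.6% of saturation. I therefore treated dissolved gas as nearly constant, which makes the late steps pseudo-first-order, and I expected percentages to depend little on charge. So I took north's 13.7% for the flask. One number was not enough earlier: south-east read 17.7% at 12.0 h and north 15.4% at 0.500 d, a gap of 2.3 percentage points. That this gap closes by 3.0 d was my assumption.

**The forecast.** It gave 15.8% and 90%, reading the target as “a quasi-steady level that tracks the pool”. My target is lower and my saturation higher.

**The result.**

    gas phase ⇌ dissolved gas, rate k1*(csat - [dissolved gas]) (kL = 0.0150 min⁻¹)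
    substrate + dissolved gas ⇌ target (K = 9.00 M⁻¹, k = 0.370 M⁻¹ min⁻¹)
    dissolved gas + target → over-reacted product (k = 0.00800 M⁻¹ min⁻¹)
    substrate ⇌ dormant form (K = 0.890, k = 0.00960 min⁻¹)

The flask gave 13.8% of target and dissolved gas at 93.7% of saturation, a shortfall of 6.30% of saturation beside a gas number of 0.0642. With 0.30 M of substrate, the gas number scales with the charge to 0.0385, which puts dissolved gas at 0.0481 M. That neighbour flask held 0.0481 M at 3.00 d, and its target stood at 13.8%.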